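The flasks dawn, winter and autumn were to be read at 4.0 d, 5.0 d and 6.0 d, and I wanted to reckon beforehand what would stand in them then.

| setting | ash | elm | dawn | winter | autumn |
|---|---|---|---|---|---|
| starting material | 0.025 M | 0.038 M | 0.050 M | 0.050 M | 0.050 M |
| reagent | 0.0475 M | 0.0475 M | 0.0475 M | 0.0475 M | 0.0475 M |
| remark | run made earlier | run made earlier |  |  |  |
| time |  |  | 4.0 d | 5.0 d | 6.0 d |

| run | time / d | intermediate / % | starting material / % | product / % |
|---|---|---|---|---|
| ash | 0.250 | 45.3 | 43.1 | 10.9 |
| ash | 0.417 | 45.0 | 36.4 | 17.8 |
| ash | 0.625 | 40.8 | 31.8 | 28.3 |
| ash | 1.25 | 24.3 | 25.9 | 51.1 |
| ash | 2.08 | 11.6 | 23.4 | 64.8 |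
| ash | 3.00 | 5.4 | 21.8 | 72.3 |
| elm | 0.500 | 38.8 | 39.8 | 19.5 |
| elm | 1.04 | 24.3 | 35.3 | 39.2 |
| elm | 1.67 | 12.7 | 34.6 | 51.7 |
| elm | 2.00 | 9.4 | 33.8 | 57.1 |
| elm | 2.50 | 5.5 | 33.9 | 59.9 |
| elm | 3.00 | 3.1 | 33.9 | 61.9 |

(standard deviation of a reading: 0.5 percentage points)

- which of these there is most of at the end, counted by the starting material in it, dawn (product / starting material / intermediate)
- which of these there is most of at the end, counted by the starting material in it, winter (product / starting material / intermediate)
- which of these there is most of at the end, counted by the starting material in it, autumn (product / starting material / intermediate)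
- the largest of these amounts at the end, in percent of the starting material charged, dawn
- the largest of these amounts at the end, in percent of the starting material charged, winter
- the largest of these amounts at the end, in percent of the starting material charged, autumn

- a reading or a percentage of product counts all its forms, free or not

I built the flask up one process at a time. Taking first the main step by itself, one reagent turns one starting material into intermediate, and reagent is the limiting reagent because c(reagent) 0.0475 M is less than c(starting material) 0.050 M, which leaves 5.00% of the starting material.

Next I added intermediate going on to product. In elm, with starting material near 33.9%, intermediate fell from 12.7% to 3.1% between 1.67 d and 3.00 d, a reading of 0.654 d for its half-life. So dawn's reading time, counted from the start, was 6.12 half-lives and autumn's 9.17, and I reckoned that 1.44% and 0.173% of what was converted would still be intermediate in those flasks.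

But ash and elm were each charged with more reagent than starting material, and still at the last readings starting material stood at 21.8% in ash and 33.9% in elm. Counting the full reagent charge as used by the last reading, ash spent 2.43 reagent per starting material converted and elm 1.89, at charge ratios c(reagent)/c(starting material) of 1.90 and 1.25. So I took it that some reagent went another way, and more of it per starting material converted at the higher ratio. 0.829 is the slope of the straight line through those two, and carried down to 0.950 it gave 1.64 for the reagent price, the reagent spent per starting material converted. That converts 57.8% and leaves 42.2% of the starting material. With the half-lives, I expected product at 57.0%, 57.6% and 57.7% in dawn, winter and autumn, ahead of starting material.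

The forecast gave starting material at 49.7% for dawn, product at 50.1% for winter and product at 50.6% for autumn, and said: “This is a near tie, so the labels are uncertain, especially dawn.”

The flasks gave product at 56.5% in dawn, product at 57.1% in winter and product at 57.2% in autumn.

    starting material + reagent → intermediate (k = 0.121 /M/min)
    intermediate → product (k = 7.62 × 10⁻⁴ /min)
    2 reagent → homo dimer (k = 0.0757 /M/min)
    crystals ⇌ product, rate k4*(cs4 - [product]) while solid is left; crystals form when [product] > cs4 (solubility = 28.0 mM, k = 0.401 /min)

At 4.00 d dawn held starting material at 42.7% and reagent at 0%, a reagent price of 1.66 against my 1.64. Left until 40.0 d, dawn reaches product 57.3%, up by 0.80 percentage points, about the 0.847% of intermediate present at the reading, while starting material stays at 42.7% and reagent at 0%. A neighbour flask, the same as dawn but with 0.012 M of reagent, lies far down the line, which gives a price of 1.05. At 4.00 d it held reagent at 0% and starting material at 79%, a price of 1.15.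

The data were computed from invented constants.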